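**Retrosynthetic overview**

1. The target is a C3–C3'-linked biflavanone (unit A unprimed, unit B primed). Only the aryl ring on C2' of unit B has a free para-hydroxyl; the aryl ring on C2 of unit A is its methyl ether. So only C2' can be reached through a para-quinone methide, and the O1'–C2' bond (pyranone ring of unit B) is made last, before debenzylation.
2. O1–C2 of the 2,3-cis unit A: catalytic oxa-Michael closure of a 2'-hydroxychalcone, with kinetic protonation at C3.
3. C2=C3: aldol condensation of 4-methoxybenzaldehyde at the free methylene of an (R)-2-benzyl-1,4-diaryl-1,4-diketone; C3' comes from asymmetric hydrogenation of the 2-arylidene diketone.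
4. C3–C3': oxidative homocoupling of two molecules of the enolate of 2',4',6'-tris(benzyloxy)acetophenone.
5. Ring order: rings A and A' are bought in the acetophenone; then the pyranone ring of unit A (step 8); then the pyranone ring of unit B (step 9).

Key step: step 9

For the two chiral catalysts (steps 5 and 8), the form that furnishes the drawn product is meant; each has a mirror-image or pseudo-enantiomeric partner, so the hand of either step can be matched to the required configuration without changing the route.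

**Route**

Step 1
Reactants: 1 2',4',6'-trihydroxyacetophenone
Product: 2 1-[2,4,6-tris(benzyloxy)phenyl]ethanone
Conditions: BnBr (3.5 equiv), K2CO3, DMF, 80 °C
Reagents that add atoms: benzyl bromide, BrCc1ccccc1
Why: Williamson ether synthesis on all three phenols; the two hydrogen-bonded ortho hydroxyls are alkylated only in DMF with heating, which is why these conditions are chosen.

Step 2
Reactants: 2 1-[2,4,6-tris(benzyloxy)phenyl]ethanone (two molecules, joined to each other)
Product: 4 1,4-bis[2,4,6-tris(benzyloxy)phenyl]butane-1,4-dione, via lithium enolate 3 (not isolated)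
Conditions: LDA (1.05 equiv), THF, −78 °C; then CuCl2 (1.1 equiv), DMF, −78 °C to rt
Reagents that add atoms: a second molecule of 2, 1-[2,4,6-tris(benzyloxy)phenyl]ethanone, CC(=O)c1c(OCc2ccccc2)cc(OCc2ccccc2)cc1OCc1ccccc1
Why: Oxidative enolate homocoupling: each of two molecules of methyl ketone enolate 3 is oxidised by one equivalent of CuCl2 and the two α-carbons are joined, which forms the C3–C3' bond of the symmetric 1,4-diketone with both halves of 4 coming from 2.

Step 3
Reactants: 5 4-hydroxybenzaldehyde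
Product: 6 4-(methoxymethoxy)benzaldehyde
Conditions: MOMCl, iPr2NEt, CH2Cl2, 0 °C to rt
Reagents that add atoms: chloromethyl methyl ether, COCCl
Why: Williamson-type O-alkylation masks the phenol as an acetal that survives strong base and hydrogenation and is removed together with the ortho benzyl ethers in step 7.

Step 4
Reactants: 4 1,4-bis[2,4,6-tris(benzyloxy)phenyl]butane-1,4-dione; 6 4-(methoxymethoxy)benzaldehyde
Product: 10 (2E)-2-[4-(methoxymethoxy)benzylidene]-1,4-bis[2,4,6-tris(benzyloxy)phenyl]butane-1,4-dione, via lithium enolate 7 (not isolated), via lithium aldolate 8 (not isolated), via mesylate 9 (not isolated)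
Conditions: LiHMDS (1.0 equiv), THF, −78 °C; 6; then MsCl, Et3N, −78 to 0 °C
Reagents that add atoms: none
Why: Directed aldol condensation (aldol addition of the mono-enolate, mesylation, E1cB elimination); one equivalent of base limits the reaction to one methylene, and the elimination should give the E-alkene with the aryl group trans to the aroyl group.

Step 5
Reactants: 10 (2E)-2-[4-(methoxymethoxy)benzylidene]-1,4-bis[2,4,6-tris(benzyloxy)phenyl]butane-1,4-dione
Product: 11 (2R)-2-[4-(methoxymethoxy)benzyl]-1,4-bis[2,4,6-tris(benzyloxy)phenyl]butane-1,4-dione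
Conditions: [Ir(cod)(tBu-PHOX)][B(C6H3(CF3)2)4] (2 mol %, enantiomer giving the (R)-diketone; tBu-PHOX = 4-tert-butyl-2-[2-(diphenylphosphanyl)phenyl]-4,5-dihydrooxazole), H2 (50 bar), CH2Cl2, rt
Reagents that add atoms: none
Why: Iridium N,P-ligand-catalysed asymmetric hydrogenation of an α-substituted α,β-unsaturated ketone: the ligand directs H2 to one face of the trisubstituted E-alkene and sets C3' (R), and the homogeneous catalyst does not touch benzyl ethers, the MOM ether or the hindered ketones.

Step 6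
Reactants: 11 (2R)-2-[4-(methoxymethoxy)benzyl]-1,4-bis[2,4,6-tris(benzyloxy)phenyl]butane-1,4-dione; 12 4-methoxybenzaldehyde
Product: 16 (2E,3R)-2-(4-methoxybenzylidene)-3-[4-(methoxymethoxy)benzyl]-1,4-bis[2,4,6-tris(benzyloxy)phenyl]butane-1,4-dione, via lithium enolate 13 (not isolated), via lithium aldolate 14 (not isolated), via mesylate 15 (not isolated)
Conditions: LiHMDS (1.05 equiv), THF, −78 °C; 12; then MsCl, Et3N, −78 to −20 °C
Reagents that add atoms: none
Why: Directed aldol condensation through the kinetic enolate: the bulky amide should deprotonate the less hindered C3 methylene and not the C3' methine, and mesylation with E1cB elimination by the weak base Et3N should give the E-enone without enolising C3'.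

Step 7
Reactants: 16 (2E,3R)-2-(4-methoxybenzylidene)-3-[4-(methoxymethoxy)benzyl]-1,4-bis[2,4,6-tris(benzyloxy)phenyl]butane-1,4-dione
Product: 17 (2E,3R)-1,4-bis[2,4-bis(benzyloxy)-6-hydroxyphenyl]-3-(4-hydroxybenzyl)-2-(4-methoxybenzylidene)butane-1,4-dione
Conditions: BCl3 (3.3 equiv), CH2Cl2, −78 °C; MeOH quench at −78 °C
Reagents that add atoms: none
Why: Chelation-directed Lewis-acid ether cleavage: BCl3 bound to each aryl ketone carbonyl removes one ortho benzyl ether per ring and also the acetal-type MOM ether at −78 °C, while the non-chelated benzyl ethers and the aryl methyl ether should survive and the boron-bound phenoxide cannot add to the enone before the cold quench.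

Step 8
Reactants: 17 (2E,3R)-1,4-bis[2,4-bis(benzyloxy)-6-hydroxyphenyl]-3-(4-hydroxybenzyl)-2-(4-methoxybenzylidene)butane-1,4-dione
Product: 19 (2S,3S)-5,7-bis(benzyloxy)-3-{(2R)-1-[2,4-bis(benzyloxy)-6-hydroxyphenyl]-3-(4-hydroxyphenyl)-1-oxopropan-2-yl}-2-(4-methoxyphenyl)chroman-4-one, via enol 18 (not isolated)
Conditions: N-[3,5-bis(trifluoromethyl)phenyl]thiourea of 9-amino-9-deoxy-epi-quinine or 9-amino-9-deoxy-epi-quinidine (10 mol %, pseudo-enantiomer chosen for the C2 configuration of 19), toluene, −20 °C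
Reagents that add atoms: none
Why: Asymmetric intramolecular oxa-Michael addition under bifunctional tertiary amine–thiourea catalysis: the catalyst-bound ring A phenol should add to one face of the enone to set C2 (S), enol 18 should be protonated at C3 anti to the pseudo-axial 4-methoxyphenyl group to give the kinetic 2,3-cis isomer (3S), and the low temperature and weak base should leave C3' (R) from step 5 in place.

Step 9
Reactants: 19 (2S,3S)-5,7-bis(benzyloxy)-3-{(2R)-1-[2,4-bis(benzyloxy)-6-hydroxyphenyl]-3-(4-hydroxyphenyl)-1-oxopropan-2-yl}-2-(4-methoxyphenyl)chroman-4-one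
Product: 21 (2S,3S)-5,7-bis(benzyloxy)-3-[(2R,3S)-5,7-bis(benzyloxy)-2-(4-hydroxyphenyl)-4-oxochroman-3-yl]-2-(4-methoxyphenyl)chroman-4-one, via quinone methide 20 (not isolated)
Conditions: DDQ (1.05 equiv), 1,4-dioxane, rt
Reagents that add atoms: none
Why: DDQ dehydrogenates the 4-hydroxybenzyl group of 19 (charge-transfer complex, then loss of a hydride equivalent from the benzylic CH2) to para-quinone methide 20, whose exocyclic carbon (the future C2') is a vinylogous Michael acceptor; the ortho hydroxyl of ring A' adds to it in a 1,6-conjugate addition and the ring rearomatises to the 4-hydroxyphenyl group. The closest known reaction type is the DDQ-mediated oxidative cyclisation of 1-(2-hydroxyaryl)-3-(4-hydroxyphenyl)propanes and 2'-hydroxydihydrochalcones to flavans and flavanones, together with oxygen trapping of DDQ-generated quinone methides. The pyranone ring of unit B closes in the 6-exo-trig mode, since the attacked C=C lies outside the new ring. The new stereocentre C2' is controlled by the existing C3' centre: in the half-chair transition state the quinoid ring and the bulky flavanone substituent on C3' should both sit pseudo-equatorial, which gives the 2',3'-trans (2'R,3'S) arrangement, and any reversible reopening through the quinone methide would lead to the same isomer. The step needs chemoselectivity for the benzylic CH2 of unit B over C2–H of unit A and the four benzyl ethers; the single free para-phenol secures it, because only that ring can become a neutral quinone methide under these mild conditions, and the neutral medium should leave the enolisable C3 and C3' centres and the cis unit A untouched.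

Step 10
Reactants: 21 (2S,3S)-5,7-bis(benzyloxy)-3-[(2R,3S)-5,7-bis(benzyloxy)-2-(4-hydroxyphenyl)-4-oxochroman-3-yl]-2-(4-methoxyphenyl)chroman-4-one
Product: 22 (2S,3S)-5,7-dihydroxy-3-[(2R,3S)-5,7-dihydroxy-2-(4-hydroxyphenyl)-4-oxochroman-3-yl]-2-(4-methoxyphenyl)chroman-4-one (CNP0196568.4)
Conditions: H2 (1 atm), Pd/C (10 %), EtOAc/THF, rt
Reagents that add atoms: none
Why: Catalytic hydrogenolysis of the four aryl benzyl ethers under neutral conditions; the ketones, the aryl methyl ether and the cyclic O1–C2 and O1'–C2' bonds react more slowly at 1 atm, and no acid or base is present to epimerise C3 or C3' or open the rings.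

**Compound list**

1 | 2',4',6'-trihydroxyacetophenone | CC(=O)c1c(O)cc(O)cc1O | starting material
2 | 1-[2,4,6-tris(benzyloxy)phenyl]ethanone | CC(=O)c1c(OCc2ccccc2)cc(OCc2ccccc2)cc1OCc1ccccc1 | intermediate
3 | lithium enolate of 2 (not isolated) | C=C([O-])c1c(OCc2ccccc2)cc(OCc2ccccc2)cc1OCc1ccccc1.[Li+] | intermediate
4 | 1,4-bis[2,4,6-tris(benzyloxy)phenyl]butane-1,4-dione | O=C(CCC(=O)c1c(OCc2ccccc2)cc(OCc2ccccc2)cc1OCc1ccccc1)c1c(OCc2ccccc2)cc(OCc2ccccc2)cc1OCc1ccccc1 | intermediate
5 | 4-hydroxybenzaldehyde | O=Cc1ccc(O)cc1 | starting material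
6 | 4-(methoxymethoxy)benzaldehyde | COCOc1ccc(C=O)cc1 | intermediate
7 | lithium mono-enolate of 4 (not isolated) | [Li+].[O-]C(=CCC(=O)c1c(OCc2ccccc2)cc(OCc2ccccc2)cc1OCc1ccccc1)c1c(OCc2ccccc2)cc(OCc2ccccc2)cc1OCc1ccccc1 | intermediate
8 | lithium aldolate from 7 and 6, mixture of diastereomers (not isolated) | [Li+].[O-]C(c1ccc(OCOC)cc1)C(CC(=O)c1c(OCc2ccccc2)cc(OCc2ccccc2)cc1OCc1ccccc1)C(=O)c1c(OCc2ccccc2)cc(OCc2ccccc2)cc1OCc1ccccc1 | intermediate
9 | mesylate of aldol 8, mixture of diastereomers (not isolated) | CS(=O)(=O)OC(c1ccc(OCOC)cc1)C(CC(=O)c1c(OCc2ccccc2)cc(OCc2ccccc2)cc1OCc1ccccc1)C(=O)c1c(OCc2ccccc2)cc(OCc2ccccc2)cc1OCc1ccccc1 | intermediate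
10 | (2E)-2-[4-(methoxymethoxy)benzylidene]-1,4-bis[2,4,6-tris(benzyloxy)phenyl]butane-1,4-dione | COCOc1ccc(/C=C(/C(=O)c2c(OCc3ccccc3)cc(OCc3ccccc3)cc2OCc2ccccc2)CC(=O)c2c(OCc3ccccc3)cc(OCc3ccccc3)cc2OCc2ccccc2)cc1 | intermediate
11 | (2R)-2-[4-(methoxymethoxy)benzyl]-1,4-bis[2,4,6-tris(benzyloxy)phenyl]butane-1,4-dione | O=C(C[C@@H](Cc1ccc(OCOC)cc1)C(=O)c1c(OCc2ccccc2)cc(OCc2ccccc2)cc1OCc1ccccc1)c1c(OCc2ccccc2)cc(OCc2ccccc2)cc1OCc1ccccc1 | intermediate
12 | 4-methoxybenzaldehyde | COc1ccc(C=O)cc1 | starting material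
13 | lithium enolate of 11 at the C3 methylene (not isolated) | [Li+].[O-]C(=C[C@@H](Cc1ccc(OCOC)cc1)C(=O)c1c(OCc2ccccc2)cc(OCc2ccccc2)cc1OCc1ccccc1)c1c(OCc2ccccc2)cc(OCc2ccccc2)cc1OCc1ccccc1 | intermediate
14 | lithium aldolate from 13 and 12, mixture at the two new centres (not isolated) | [Li+].[O-]C(c1ccc(OC)cc1)C(C(=O)c1c(OCc2ccccc2)cc(OCc2ccccc2)cc1OCc1ccccc1)[C@@H](Cc1ccc(OCOC)cc1)C(=O)c1c(OCc2ccccc2)cc(OCc2ccccc2)cc1OCc1ccccc1 | intermediate
15 | mesylate of aldol 14, mixture at the two new centres (not isolated) | CS(=O)(=O)OC(c1ccc(OC)cc1)C(C(=O)c1c(OCc2ccccc2)cc(OCc2ccccc2)cc1OCc1ccccc1)[C@@H](Cc1ccc(OCOC)cc1)C(=O)c1c(OCc2ccccc2)cc(OCc2ccccc2)cc1OCc1ccccc1 | intermediate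
16 | (2E,3R)-2-(4-methoxybenzylidene)-3-[4-(methoxymethoxy)benzyl]-1,4-bis[2,4,6-tris(benzyloxy)phenyl]butane-1,4-dione | COc1ccc(/C=C(/C(=O)c2c(OCc3ccccc3)cc(OCc3ccccc3)cc2OCc2ccccc2)[C@@H](Cc2ccc(OCOC)cc2)C(=O)c2c(OCc3ccccc3)cc(OCc3ccccc3)cc2OCc2ccccc2)cc1 | intermediate
17 | (2E,3R)-1,4-bis[2,4-bis(benzyloxy)-6-hydroxyphenyl]-3-(4-hydroxybenzyl)-2-(4-methoxybenzylidene)butane-1,4-dione | COc1ccc(/C=C(/C(=O)c2c(O)cc(OCc3ccccc3)cc2OCc2ccccc2)[C@@H](Cc2ccc(O)cc2)C(=O)c2c(O)cc(OCc3ccccc3)cc2OCc2ccccc2)cc1 | intermediate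
18 | C3=C4 enol (2H-chromen-4-ol) tautomer of 19 (not isolated) | COc1ccc([C@H]2Oc3cc(OCc4ccccc4)cc(OCc4ccccc4)c3C(O)=C2[C@@H](Cc2ccc(O)cc2)C(=O)c2c(O)cc(OCc3ccccc3)cc2OCc2ccccc2)cc1 | intermediate
19 | (2S,3S)-5,7-bis(benzyloxy)-3-{(2R)-1-[2,4-bis(benzyloxy)-6-hydroxyphenyl]-3-(4-hydroxyphenyl)-1-oxopropan-2-yl}-2-(4-methoxyphenyl)chroman-4-one (2,3-cis; key-step precursor) | COc1ccc([C@H]2Oc3cc(OCc4ccccc4)cc(OCc4ccccc4)c3C(=O)[C@H]2[C@@H](Cc2ccc(O)cc2)C(=O)c2c(O)cc(OCc3ccccc3)cc2OCc2ccccc2)cc1 | intermediate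
20 | para-quinone methide of 19 (4-hydroxybenzyl group oxidised to the 4-oxocyclohexa-2,5-dienylidene-methyl group; not isolated) | COc1ccc([C@H]2Oc3cc(OCc4ccccc4)cc(OCc4ccccc4)c3C(=O)[C@H]2[C@@H](C=C2C=CC(=O)C=C2)C(=O)c2c(O)cc(OCc3ccccc3)cc2OCc2ccccc2)cc1 | intermediate
21 | (2S,3S)-5,7-bis(benzyloxy)-3-[(2R,3S)-5,7-bis(benzyloxy)-2-(4-hydroxyphenyl)-4-oxochroman-3-yl]-2-(4-methoxyphenyl)chroman-4-one | COc1ccc([C@H]2Oc3cc(OCc4ccccc4)cc(OCc4ccccc4)c3C(=O)[C@H]2[C@@H]2C(=O)c3c(OCc4ccccc4)cc(OCc4ccccc4)cc3O[C@H]2c2ccc(O)cc2)cc1 | intermediate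
22 | (2S,3S)-5,7-dihydroxy-3-[(2R,3S)-5,7-dihydroxy-2-(4-hydroxyphenyl)-4-oxochroman-3-yl]-2-(4-methoxyphenyl)chroman-4-one (unit A 2,3-cis, unit B 2',3'-trans) | COc1ccc([C@H]2Oc3cc(O)cc(O)c3C(=O)[C@H]2[C@@H]2C(=O)c3c(O)cc(O)cc3O[C@H]2c2ccc(O)cc2)cc1 | target

**Step count and risks**

Total steps: 10. Longest linear sequence: 9 steps (steps 1, 2, 4, 5, 6, 7, 8, 9, 10 from compound 1); step 3 is a one-step side branch.

Steps most likely to fail:

1. Step 9 (key step). If O-attack by the hydrogen-bonded ring A' hydroxyl is slow, quinone methide 20 may tautomerise to the 4-hydroxychalcone by loss of the C3' proton, which would erase C3'. It may also be dehydrogenated further, and DDQ may begin to abstract hydride from C2–H of unit A. Fallback, from 19 back to 21: the oxidation is run with DDQ in CH2Cl2/MeOH at 0 °C, so that the solvent intercepts the quinone methide as it forms and gives the C2'-methyl ether F1 (both C2' epimers), leaving no time for tautomerisation. F1 is then ionised with catalytic Sc(OTf)3 in CH2Cl2 at −20 °C. Loss of methanol regenerates the O-protonated quinone methide in an acidic medium in which C3'–H is not removed, and the ring A' hydroxyl closes the ring to 21 under thermodynamic, trans-selective control.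

2. Step 8. Three processes threaten it: enolisation of the product by the amine catalyst with drift from the kinetic 2,3-cis to the trans isomer; insufficient or mismatched facial control at C2 because the substrate already carries C3'; and epimerisation of the doubly activated C3'–H of enone 17 before ring closure. Fallback, from 11 back to 19: C2 is set by C–C bond formation on a closed pyranone instead of C–O closure. BCl3 at −78 °C (as in step 7) converts 11 into triphenol diketone F2. N,N-Dimethylformamide dimethyl acetal in toluene at 80 °C condenses only at the C3 methylene, the only α-CH2 in F2, to give enaminone F3. On mild acidification the ring A hydroxyl adds to the enaminone and dimethylamine is lost, which closes the 3-substituted chromone F4. Conjugate addition of 4-methoxyphenylboronic acid with Pd(OCOCF3)2 and 4-tert-butyl-2-(pyridin-2-yl)-4,5-dihydrooxazole of the appropriate handedness (NH4PF6, H2O, 1,2-dichloroethane, 60 °C) then delivers the aryl group to C2 under ligand control. Protonation of the palladium enolate at C3 anti to the new aryl group should give the cis compound 19.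

3. Step 5. The hindered trisubstituted enone may be hydrogenated slowly or with poor facial discrimination, and acidic iridium hydride species may attack the MOM ether. Fallback, from 10 back to 11: conjugate reduction of 10 with [(Ph3P)CuH]6 in toluene gives racemic diketone F5, which is resolved by preparative chromatography on a chiral stationary phase (cellulose tris(3,5-dimethylphenylcarbamate)); the (R)-enantiomer is 11.

**Further compounds**

F1 | step 9 | C2'-methoxy derivative of 19: (2S,3S)-5,7-bis(benzyloxy)-3-{1-[2,4-bis(benzyloxy)-6-hydroxyphenyl]-3-(4-hydroxyphenyl)-3-methoxy-1-oxopropan-2-yl}-2-(4-methoxyphenyl)chroman-4-one, C3' as in 19, both epimers at the methoxylated carbon | COc1ccc([C@H]2Oc3cc(OCc4ccccc4)cc(OCc4ccccc4)c3C(=O)[C@H]2[C@@H](C(OC)c2ccc(O)cc2)C(=O)c2c(O)cc(OCc3ccccc3)cc2OCc2ccccc2)cc1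
F2 | step 8 | (2R)-1,4-bis[2,4-bis(benzyloxy)-6-hydroxyphenyl]-2-(4-hydroxybenzyl)butane-1,4-dione | O=C(C[C@@H](Cc1ccc(O)cc1)C(=O)c1c(O)cc(OCc2ccccc2)cc1OCc1ccccc1)c1c(O)cc(OCc2ccccc2)cc1OCc1ccccc1
F3 | step 8 | (3R)-1,4-bis[2,4-bis(benzyloxy)-6-hydroxyphenyl]-2-[(dimethylamino)methylidene]-3-(4-hydroxybenzyl)butane-1,4-dione (enaminone, alkene geometry not defined) | CN(C)C=C(C(=O)c1c(O)cc(OCc2ccccc2)cc1OCc1ccccc1)[C@@H](Cc1ccc(O)cc1)C(=O)c1c(O)cc(OCc2ccccc2)cc1OCc1ccccc1
F4 | step 8 | 5,7-bis(benzyloxy)-3-{(2R)-1-[2,4-bis(benzyloxy)-6-hydroxyphenyl]-3-(4-hydroxyphenyl)-1-oxopropan-2-yl}-4H-chromen-4-one | O=c1c([C@@H](Cc2ccc(O)cc2)C(=O)c2c(O)cc(OCc3ccccc3)cc2OCc2ccccc2)coc2cc(OCc3ccccc3)cc(OCc3ccccc3)c12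
F5 | step 5 | racemic 2-[4-(methoxymethoxy)benzyl]-1,4-bis[2,4,6-tris(benzyloxy)phenyl]butane-1,4-dione | O=C(CC(Cc1ccc(OCOC)cc1)C(=O)c1c(OCc2ccccc2)cc(OCc2ccccc2)cc1OCc1ccccc1)c1c(OCc2ccccc2)cc(OCc2ccccc2)cc1OCc1ccccc1
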